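## Retrosynthetic overview

1. Target ⇐ global desilylation of its tetra-TIPS ether.
2. The dihydrobenzofuran (the only ring formed) ⇐ 5-exo intramolecular oxa-Michael (1,6-) addition of the ortho-phenol to a p-quinone methide, released from a 1-(4-hydroxyphenyl)-2,2-diarylethanol; C2 is set trans to C3.
3. That carbinol ⇐ 4-oxyphenyl Grignard + (S)-α,α-diarylacetaldehyde ⇐ periodate cleavage of a 3,3-diaryl-propane-1,2-diol.
4. C3 stereocentre ⇐ Cu-catalysed SN2 opening (inversion) of a Sharpless (2S,3S)-3-arylglycidol by an aryl Grignard that already carries the E-stilbene (chemoselective Heck).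
5. Both resorcinol rings come from 3,5-dihydroxybenzaldehyde; the other two rings from 2-bromophenol and 4-bromophenol.

Assumption: protecting-group, olefination and heteroatom-transfer reagents (TIPSCl, MOMCl, Wittig reagents, NIS, t-BuOOH) are treated as reagents with SMILES, not numbered compounds; the carbinol centre of 17/18 is an inconsequential epimer mixture because it becomes sp2 in 19.

Abbreviations: TIPS = triisopropylsilyl; MOM = methoxymethyl; ArT = 3,5-bis(triisopropylsilyloxy)phenyl.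

## Route

Step 1
Reactants: 1 3,5-dihydroxybenzaldehyde
Product: 2 3,5-bis(triisopropylsilyloxy)benzaldehyde
Conditions: TIPSCl (2.3 equiv), imidazole (5 equiv), DMF, rt
Reagents that add atoms: triisopropylsilyl chloride CC(C)[Si](Cl)(C(C)C)C(C)C
Why: Standard phenol O-silylation; aryl TIPS ethers survive every later step, including the acidic MOM cleavage, and come off with fluoride at the end.

Step 2
Reactants: 2 3,5-bis(triisopropylsilyloxy)benzaldehyde
Product: 3 ethyl (E)-3-ArT-prop-2-enoate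
Conditions: Ph3P=CHCO2Et (1.2 equiv), toluene, 80 °C
Reagents that add atoms: ethyl (triphenylphosphoranylidene)acetate CCOC(=O)C=P(c1ccccc1)(c1ccccc1)c1ccccc1
Why: Wittig olefination with a stabilised ylide is base-free and strongly E-selective.

Step 3
Reactants: 3 ethyl (E)-3-ArT-prop-2-enoate
Product: 4 (E)-3-ArT-prop-2-en-1-ol
Conditions: DIBAL-H (2.5 equiv), CH2Cl2, −78 °C; Rochelle salt work-up
Reagents that add atoms: none
Why: DIBAL 1,2-reduction of the enoate gives the E-allylic alcohol without touching the aryl silyl ethers.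

Step 4
Reactants: 4 (E)-3-ArT-prop-2-en-1-ol
Product: 5 [(2S,3S)-3-ArT-oxiran-2-yl]methanol
Conditions: Ti(Oi-Pr)4 (10 mol %), L-(+)-diethyl tartrate (12 mol %), t-BuOOH (2 equiv), 4 Å MS, CH2Cl2, −20 °C
Reagents that add atoms: tert-butyl hydroperoxide CC(C)(C)OO
Why: Sharpless asymmetric epoxidation of an E-cinnamyl alcohol with L-(+)-tartrate gives the (2S,3S)-glycidol (typically ≥95% ee); this is the source of all absolute stereochemistry.

Step 5
Reactants: 2 3,5-bis(triisopropylsilyloxy)benzaldehyde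
Product: 6 3,5-bis(triisopropylsilyloxy)styrene
Conditions: Ph3PCH3Br (1.3 equiv), KOt-Bu (1.25 equiv), THF, 0 °C → rt (ylide pre-formed)
Reagents that add atoms: methyltriphenylphosphonium bromide C[P+](c1ccccc1)(c1ccccc1)c1ccccc1.[Br-]
Why: Wittig methylenation of the shared aldehyde gives the styrene for the Heck reaction.

Step 6
Reactants: 7 2-bromophenol
Product: 8 2-bromo-4-iodophenol
Conditions: NIS (1.05 equiv), TsOH·H2O (10 mol %), MeCN, rt
Reagents that add atoms: N-iodosuccinimide O=C1CCC(=O)N1I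
Why: Electrophilic aromatic iodination goes para to the phenol OH, giving a ring with two halogens of different reactivity.

Step 7
Reactants: 8 2-bromo-4-iodophenol
Product: 9 2-bromo-4-iodo-1-(methoxymethoxy)benzene
Conditions: MOMCl (1.5 equiv), i-Pr2NEt (2 equiv), CH2Cl2, 0 °C → rt
Reagents that add atoms: chloromethyl methyl ether COCCl
Why: O-alkylation to the MOM ether, which tolerates an ortho C–Mg bond (an ortho silyl ether would risk O→C silyl migration).

Step 8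
Reactants: 9 2-bromo-4-iodo-1-(methoxymethoxy)benzene; 6 3,5-bis(triisopropylsilyloxy)styrene
Product: 10 2-bromo-1-(methoxymethoxy)-4-[(E)-2-ArT-ethenyl]benzene
Conditions: Pd(OAc)2 (3 mol %), n-Bu4NCl (1 equiv), NaHCO3 (2.5 equiv), DMF, 60 °C
Reagents that add atoms: none
Why: Ligand-free (Jeffery) Mizoroki–Heck coupling reacts at C–I only and leaves the hindered, electron-rich C–Br untouched; syn-insertion/syn-β-H elimination gives the E-stilbene.

Step 9
Reactants: 10 2-bromo-1-(methoxymethoxy)-4-[(E)-2-ArT-ethenyl]benzene; 5 [(2S,3S)-3-ArT-oxiran-2-yl]methanol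
Product: 12 (2R,3S)-3-ArT-3-[2-(methoxymethoxy)-5-[(E)-2-ArT-ethenyl]phenyl]propane-1,2-diol, via aryl Grignard 11 (not isolated)
Conditions: 10 (1.5 equiv), Mg, LiCl, THF, rt; CuI (10 mol %), −40 °C; then 5 (pre-treated with i-PrMgCl, 1.0 equiv, THF, −40 °C), −40 → 0 °C; aq. NH4Cl
Reagents that add atoms: none
Why: Copper-catalysed Grignard opening of a 3-aryl-2,3-epoxy alcohol occurs at the benzylic C3 by SN2 with inversion, so the (3S)-epoxide gives the (3S)-diarylmethine that becomes C3 of the target (the meta-oxygenated aryl group does not favour SN1 leakage).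

Step 10
Reactants: 12 (2R,3S)-3-ArT-3-[2-(methoxymethoxy)-5-[(E)-2-ArT-ethenyl]phenyl]propane-1,2-diol
Product: 13 (2S)-2-ArT-2-[2-(methoxymethoxy)-5-[(E)-2-ArT-ethenyl]phenyl]acetaldehyde
Conditions: NaIO4 (1.5 equiv), THF–pH 7 buffer 2:1, 0 °C, 30 min; used crude at once
Reagents that add atoms: none
Why: Neutral periodate glycol cleavage removes C1 as formaldehyde and does not touch the stilbene, the acetal or the stereocentre (any 1,3-diol regioisomer from step 9 is not cleaved and is separated later).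

Step 11
Reactants: 14 4-bromophenol
Product: 15 1-bromo-4-(methoxymethoxy)benzene
Conditions: MOMCl (1.5 equiv), i-Pr2NEt (2 equiv), CH2Cl2, 0 °C → rt
Reagents that add atoms: chloromethyl methyl ether COCCl
Why: Phenol O-alkylation gives a Grignard-compatible precursor whose protecting group falls under the same acid that triggers the ring closure.

Step 12
Reactants: 15 1-bromo-4-(methoxymethoxy)benzene; 13 (2S)-2-ArT-2-[2-(methoxymethoxy)-5-[(E)-2-ArT-ethenyl]phenyl]acetaldehyde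
Product: 17 (1RS,2S)-2-ArT-1-[4-(methoxymethoxy)phenyl]-2-[2-(methoxymethoxy)-5-[(E)-2-ArT-ethenyl]phenyl]ethan-1-ol, via aryl Grignard 16 (not isolated)
Conditions: 15 (1.6 equiv), Mg, THF, 40 °C; 13 + LaCl3·2LiCl (1.0 equiv), THF, −78 °C, then the Grignard solution, −78 °C, 1 h; aq. NH4Cl at −78 °C
Reagents that add atoms: none
Why: Lanthanide-promoted Grignard 1,2-addition outruns enolisation of the α,α-diaryl aldehyde, so C2 (S) is kept; the new carbinol centre is left uncontrolled because it is erased in the next step.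

Step 13
Reactants: 17 (1RS,2S)-2-ArT-1-[4-(methoxymethoxy)phenyl]-2-[2-(methoxymethoxy)-5-[(E)-2-ArT-ethenyl]phenyl]ethan-1-ol
Product: 20 4-[(2S,3S)-3-ArT-5-[(E)-2-ArT-ethenyl]-2,3-dihydro-1-benzofuran-2-yl]phenol, via diphenol carbinol 18 (not isolated), via p-quinone methide 19 (not isolated)
Conditions: HCl (1.25 M in MeOH, 5 equiv), MeOH–CH2Cl2 2:1, 35 °C, Ar, dark
Reagents that add atoms: none
Why: Acid removes both MOM acetals, the freed 4-hydroxybenzylic alcohol dehydrates to the p-quinone methide, and the ortho-phenol adds to its exocyclic carbon in a 5-exo intramolecular oxa-Michael (1,6-conjugate) addition; the closure is reversible under the acid, so C2 settles trans to the C3 aryl group (2S) while C3 is untouched.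

Step 14
Reactants: 20 4-[(2S,3S)-3-ArT-5-[(E)-2-ArT-ethenyl]-2,3-dihydro-1-benzofuran-2-yl]phenol
Product: 21 (2S,3S)-trans-δ-viniferin
Conditions: TBAF (4.5 equiv), AcOH (4.5 equiv), THF, 0 °C → rt, Ar, dark
Reagents that add atoms: none
Why: Buffered fluoride desilylation of the four aryl TIPS ethers is mild enough to spare the stilbene, the benzylic aryl ether and both stereocentres.

## Compound list

1 | 3,5-dihydroxybenzaldehyde | O=Cc1cc(O)cc(O)c1 | starting material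
2 | 3,5-bis(triisopropylsilyloxy)benzaldehyde | O=Cc1cc(O[Si](C(C)C)(C(C)C)C(C)C)cc(O[Si](C(C)C)(C(C)C)C(C)C)c1 | intermediate
3 | ethyl (E)-3-[3,5-bis(triisopropylsilyloxy)phenyl]prop-2-enoate | CCOC(=O)/C=C/c1cc(O[Si](C(C)C)(C(C)C)C(C)C)cc(O[Si](C(C)C)(C(C)C)C(C)C)c1 | intermediate
4 | (E)-3-[3,5-bis(triisopropylsilyloxy)phenyl]prop-2-en-1-ol | OC/C=C/c1cc(O[Si](C(C)C)(C(C)C)C(C)C)cc(O[Si](C(C)C)(C(C)C)C(C)C)c1 | intermediate
5 | [(2S,3S)-3-[3,5-bis(triisopropylsilyloxy)phenyl]oxiran-2-yl]methanol | OC[C@@H]1O[C@H]1c1cc(O[Si](C(C)C)(C(C)C)C(C)C)cc(O[Si](C(C)C)(C(C)C)C(C)C)c1 | intermediate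
6 | 3,5-bis(triisopropylsilyloxy)styrene | C=Cc1cc(O[Si](C(C)C)(C(C)C)C(C)C)cc(O[Si](C(C)C)(C(C)C)C(C)C)c1 | intermediate
7 | 2-bromophenol | Oc1ccccc1Br | starting material
8 | 2-bromo-4-iodophenol | Oc1ccc(I)cc1Br | intermediate
9 | 2-bromo-4-iodo-1-(methoxymethoxy)benzene | COCOc1ccc(I)cc1Br | intermediate
10 | 2-bromo-1-(methoxymethoxy)-4-[(E)-2-[3,5-bis(triisopropylsilyloxy)phenyl]ethenyl]benzene | COCOc1ccc(/C=C/c2cc(O[Si](C(C)C)(C(C)C)C(C)C)cc(O[Si](C(C)C)(C(C)C)C(C)C)c2)cc1Br | intermediate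
11 | [2-(methoxymethoxy)-5-[(E)-2-[3,5-bis(triisopropylsilyloxy)phenyl]ethenyl]phenyl]magnesium bromide | COCOc1ccc(/C=C/c2cc(O[Si](C(C)C)(C(C)C)C(C)C)cc(O[Si](C(C)C)(C(C)C)C(C)C)c2)cc1[Mg]Br | intermediate
12 | (2R,3S)-3-[3,5-bis(triisopropylsilyloxy)phenyl]-3-[2-(methoxymethoxy)-5-[(E)-2-[3,5-bis(triisopropylsilyloxy)phenyl]ethenyl]phenyl]propane-1,2-diol | OC[C@H](O)[C@@H](c1cc(O[Si](C(C)C)(C(C)C)C(C)C)cc(O[Si](C(C)C)(C(C)C)C(C)C)c1)c1cc(/C=C/c2cc(O[Si](C(C)C)(C(C)C)C(C)C)cc(O[Si](C(C)C)(C(C)C)C(C)C)c2)ccc1OCOC | intermediate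
13 | (2S)-2-[3,5-bis(triisopropylsilyloxy)phenyl]-2-[2-(methoxymethoxy)-5-[(E)-2-[3,5-bis(triisopropylsilyloxy)phenyl]ethenyl]phenyl]acetaldehyde | O=C[C@@H](c1cc(O[Si](C(C)C)(C(C)C)C(C)C)cc(O[Si](C(C)C)(C(C)C)C(C)C)c1)c1cc(/C=C/c2cc(O[Si](C(C)C)(C(C)C)C(C)C)cc(O[Si](C(C)C)(C(C)C)C(C)C)c2)ccc1OCOC | intermediate
14 | 4-bromophenol | Oc1ccc(Br)cc1 | starting material
15 | 1-bromo-4-(methoxymethoxy)benzene | COCOc1ccc(Br)cc1 | intermediate
16 | [4-(methoxymethoxy)phenyl]magnesium bromide | COCOc1ccc([Mg]Br)cc1 | intermediate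
17 | (1RS,2S)-2-[3,5-bis(triisopropylsilyloxy)phenyl]-1-[4-(methoxymethoxy)phenyl]-2-[2-(methoxymethoxy)-5-[(E)-2-[3,5-bis(triisopropylsilyloxy)phenyl]ethenyl]phenyl]ethan-1-ol (C1 epimer mixture) | OC(c1ccc(OCOC)cc1)[C@@H](c1cc(O[Si](C(C)C)(C(C)C)C(C)C)cc(O[Si](C(C)C)(C(C)C)C(C)C)c1)c1cc(/C=C/c2cc(O[Si](C(C)C)(C(C)C)C(C)C)cc(O[Si](C(C)C)(C(C)C)C(C)C)c2)ccc1OCOC | intermediate
18 | (1RS,2S)-2-[3,5-bis(triisopropylsilyloxy)phenyl]-1-(4-hydroxyphenyl)-2-[2-hydroxy-5-[(E)-2-[3,5-bis(triisopropylsilyloxy)phenyl]ethenyl]phenyl]ethan-1-ol | OC(c1ccc(O)cc1)[C@@H](c1cc(O[Si](C(C)C)(C(C)C)C(C)C)cc(O[Si](C(C)C)(C(C)C)C(C)C)c1)c1cc(/C=C/c2cc(O[Si](C(C)C)(C(C)C)C(C)C)cc(O[Si](C(C)C)(C(C)C)C(C)C)c2)ccc1O | intermediate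
19 | 4-[(2S)-2-[3,5-bis(triisopropylsilyloxy)phenyl]-2-[2-hydroxy-5-[(E)-2-[3,5-bis(triisopropylsilyloxy)phenyl]ethenyl]phenyl]ethylidene]cyclohexa-2,5-dien-1-one (p-quinone methide) | O=C1C=CC(=C[C@@H](c2cc(O[Si](C(C)C)(C(C)C)C(C)C)cc(O[Si](C(C)C)(C(C)C)C(C)C)c2)c2cc(/C=C/c3cc(O[Si](C(C)C)(C(C)C)C(C)C)cc(O[Si](C(C)C)(C(C)C)C(C)C)c3)ccc2O)C=C1 | intermediate
20 | 4-[(2S,3S)-3-[3,5-bis(triisopropylsilyloxy)phenyl]-5-[(E)-2-[3,5-bis(triisopropylsilyloxy)phenyl]ethenyl]-2,3-dihydro-1-benzofuran-2-yl]phenol | Oc1ccc([C@H]2Oc3ccc(/C=C/c4cc(O[Si](C(C)C)(C(C)C)C(C)C)cc(O[Si](C(C)C)(C(C)C)C(C)C)c4)cc3[C@@H]2c2cc(O[Si](C(C)C)(C(C)C)C(C)C)cc(O[Si](C(C)C)(C(C)C)C(C)C)c2)cc1 | intermediate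
21 | (2S,3S)-trans-δ-viniferin, 5-[(E)-2-[(2S,3S)-3-(3,5-dihydroxyphenyl)-2-(4-hydroxyphenyl)-2,3-dihydro-1-benzofuran-5-yl]ethenyl]benzene-1,3-diol | Oc1ccc([C@H]2Oc3ccc(/C=C/c4cc(O)cc(O)c4)cc3[C@@H]2c2cc(O)cc(O)c2)cc1 | target

## Step count, longest linear sequence, risks and fallbacks

Total steps: 14. Longest linear sequence: 9 steps (steps 1, 2, 3, 4, 9, 10, 12, 13, 14; 1 → 2 → 3 → 4 → 5 → 12 → 13 → 17 → 20 → 21), i.e. 9/14 = 0.64 of the total.

**Step 9 (Cu-catalysed epoxide opening).** Risks are attack at C2 (1,3-diol), partial SN1 character that would erode ee, and a sluggish ortho-substituted aryl nucleophile. The fallback sets out from 2 and 10 and comes back at 13; it replaces the stereospecific opening by a catalytic asymmetric conjugate addition. Aldehyde 2 is condensed with nitromethane (NH4OAc, AcOH, 90 °C) to the nitroalkene (E)-1-(2-nitroethenyl)-3,5-bis(triisopropylsilyloxy)benzene F1. Bromide 10 is converted by Br/Li exchange (n-BuLi, −78 °C), B(OMe)3 and mild hydrolysis into [2-(methoxymethoxy)-5-[(E)-2-ArT-ethenyl]phenyl]boronic acid F2. A Rh(I)/chiral diene-catalysed Hayashi–Miyaura 1,4-addition of F2 to F1 (ligand enantiomer chosen for the S product) gives the nitroalkane 1-[(1S)-1-ArT-2-nitroethyl]-2-(methoxymethoxy)-5-[(E)-2-ArT-ethenyl]benzene F3. A buffered TiCl3 Nef reaction (aq. NH4OAc, THF, 0 °C) then delivers aldehyde 13.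

**Step 12 (aryl addition to the α,α-diaryl aldehyde formed in step 10).** The aldehyde is very acidic at C2, so a basic Grignard can enolise it, costing yield and possibly ee. The fallback sets out from 13 and comes back at 17; it swaps the preformed basic organometallic for a Nozaki–Hiyama–Kishi coupling. 4-Iodophenol is converted with MOMCl/i-Pr2NEt into 1-iodo-4-(methoxymethoxy)benzene F4, which is coupled with 13 using CrCl2 (4 equiv) and NiCl2 (2 mol %) in DMF at rt. The non-basic arylchromium species adds to the aldehyde and gives 17.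

**Step 13 (MOM cleavage / quinone methide / oxa-Michael cascade).** Under acid the quinone methide (as its O-protonated form) can lose H3 to a triarylethene, and re-protonation would erode ee; partial TIPS loss is harmless because step 14 removes these groups anyway. The fallback sets out from 12 and comes back at 18, which is then isolated, so the closure can be run separately under very mild catalysis with no MOM ethers present. Diol 12 is freed from its MOM group (HCl/MeOH, 35 °C) to the triol (2R,3S)-3-ArT-3-[2-hydroxy-5-[(E)-2-ArT-ethenyl]phenyl]propane-1,2-diol F5. Periodate cleavage gives the configurationally protected lactol (3S)-3-ArT-5-[(E)-2-ArT-ethenyl]-2,3-dihydro-1-benzofuran-2-ol F6. This is opened with excess [4-(tert-butyldimethylsilyloxy)phenyl]magnesium bromide F7 (from commercial (4-bromophenoxy)(tert-butyl)dimethylsilane and Mg) to the phenol carbinol (1RS,2S)-2-ArT-1-[4-(tert-butyldimethylsilyloxy)phenyl]-2-[2-hydroxy-5-[(E)-2-ArT-ethenyl]phenyl]ethan-1-ol F8. K2CO3 in MeOH at 0 °C removes only the aryl TBS ether and gives 18. Isolated 18 is then closed with 5 mol % diphenyl phosphate in CH2Cl2 at 0 °C through 19 to 20.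

## Further compounds

F1 | step 9 | (E)-1-(2-nitroethenyl)-3,5-bis(triisopropylsilyloxy)benzene | O=[N+]([O-])/C=C/c1cc(O[Si](C(C)C)(C(C)C)C(C)C)cc(O[Si](C(C)C)(C(C)C)C(C)C)c1
F2 | step 9 | [2-(methoxymethoxy)-5-[(E)-2-[3,5-bis(triisopropylsilyloxy)phenyl]ethenyl]phenyl]boronic acid | COCOc1ccc(/C=C/c2cc(O[Si](C(C)C)(C(C)C)C(C)C)cc(O[Si](C(C)C)(C(C)C)C(C)C)c2)cc1B(O)O
F3 | step 9 | 1-[(1S)-1-[3,5-bis(triisopropylsilyloxy)phenyl]-2-nitroethyl]-2-(methoxymethoxy)-5-[(E)-2-[3,5-bis(triisopropylsilyloxy)phenyl]ethenyl]benzene | O=[N+]([O-])C[C@@H](c1cc(O[Si](C(C)C)(C(C)C)C(C)C)cc(O[Si](C(C)C)(C(C)C)C(C)C)c1)c1cc(/C=C/c2cc(O[Si](C(C)C)(C(C)C)C(C)C)cc(O[Si](C(C)C)(C(C)C)C(C)C)c2)ccc1OCOC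
F4 | step 12 | 1-iodo-4-(methoxymethoxy)benzene | COCOc1ccc(I)cc1
F5 | step 13 | (2R,3S)-3-[3,5-bis(triisopropylsilyloxy)phenyl]-3-[2-hydroxy-5-[(E)-2-[3,5-bis(triisopropylsilyloxy)phenyl]ethenyl]phenyl]propane-1,2-diol | OC[C@H](O)[C@@H](c1cc(O[Si](C(C)C)(C(C)C)C(C)C)cc(O[Si](C(C)C)(C(C)C)C(C)C)c1)c1cc(/C=C/c2cc(O[Si](C(C)C)(C(C)C)C(C)C)cc(O[Si](C(C)C)(C(C)C)C(C)C)c2)ccc1O
F6 | step 13 | (3S)-3-[3,5-bis(triisopropylsilyloxy)phenyl]-5-[(E)-2-[3,5-bis(triisopropylsilyloxy)phenyl]ethenyl]-2,3-dihydro-1-benzofuran-2-ol (anomer mixture) | OC1Oc2ccc(/C=C/c3cc(O[Si](C(C)C)(C(C)C)C(C)C)cc(O[Si](C(C)C)(C(C)C)C(C)C)c3)cc2[C@@H]1c1cc(O[Si](C(C)C)(C(C)C)C(C)C)cc(O[Si](C(C)C)(C(C)C)C(C)C)c1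
F7 | step 13 | [4-(tert-butyldimethylsilyloxy)phenyl]magnesium bromide | CC(C)(C)[Si](C)(C)Oc1ccc([Mg]Br)cc1
F8 | step 13 | (1RS,2S)-2-[3,5-bis(triisopropylsilyloxy)phenyl]-1-[4-(tert-butyldimethylsilyloxy)phenyl]-2-[2-hydroxy-5-[(E)-2-[3,5-bis(triisopropylsilyloxy)phenyl]ethenyl]phenyl]ethan-1-ol | OC(c1ccc(O[Si](C)(C)C(C)(C)C)cc1)[C@@H](c1cc(O[Si](C(C)C)(C(C)C)C(C)C)cc(O[Si](C(C)C)(C(C)C)C(C)C)c1)c1cc(/C=C/c2cc(O[Si](C(C)C)(C(C)C)C(C)C)cc(O[Si](C(C)C)(C(C)C)C(C)C)c2)ccc1O
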